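Remark on the chemistry: the sense of induction of the chiral copper catalyst in step 2 is assumed to be selectable, since both antipodes of the leucinol-derived ligand are accessible. TBS = tert-butyl(dimethyl)silyl.

## The problem

The carbocyclic core of target 33 is numbered as a 2,3,5,6,7,7a-hexahydro-1H-indene. C1 bears the lactone oxygen, C2 the lactone carbonyl, C7 the CH2O–butyrate, and C4 the (R)-1,3,3-trimethylcyclohexyl group through its quaternary carbon C1'.

- The hardest bond is C4–C1'. It joins a carbon of the tetrasubstituted alkene C3a=C4 (shared with the cyclopentane at C3a) to a quaternary stereocentre, which is the most hindered position in the molecule.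
- C1' is stereogenic only because of a gem-dimethyl group two bonds away, and the alkene insulates it from the other four stereocentres. It must therefore be set on its own, by catalysis.
- C2, C1, C7a and C7 are contiguous. C1 and C2 are cis (the β-lactone). C7a–H is cis to the lactone oxygen. The C7 substituent is trans to C1.
- C1 and C2 can be set together in an open chain, and C1 can then control C7a. C7 has the equatorial, thermodynamically preferred arrangement, whereas hydrogen delivery to a C6=C7 alkene from the open face would be expected to give its epimer.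
- The β-lactone will not survive nucleophiles, base or heat and has to be closed last. The butyrate restricts late hydrolytic and reductive steps.
- The feature that makes the key step possible: the six-membered ring holds exactly one C=C, C3a=C4. One end carries C1' and the other carries the chain C3–C2–C1 that returns to C7a. Read backwards, C3a=C4 is an alkyne, C5–C6–C7–C7a is a 1,3-diene and C3–C2–C1 is a three-atom tether. This is the pattern of an intramolecular dienyne [4+2] cycloaddition.
- In that diene the CH2O group on C7 is necessarily cis to the tether, which creates the allylic 1,3-strain that lets C1 dictate C7a.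

## Retrosynthesis

**Lactone last (33 ⇒ 31).** The acyl–oxygen bond of the β-lactone is cut. Closure by carboxyl activation leaves the C1–O bond intact, so C1 and C2 are retained. The neighbouring cut, the C1–O bond closed with inversion, would risk decarboxylative elimination. Hydroxy acid 31 comes from imide 29 and silyl ether 28. The forward reaction asks only that the cis hydroxyl attacks the activated carboxyl; the primary hydroxyl is already a butyrate and cannot compete.

**C7 by equilibration (28 ⇒ 27 ⇒ 26 ⇒ 23).** The C7 stereocentre is traced to aldehyde 26, whose α-carbon can be equilibrated, and from there to allylic alcohol 23 with a C6=C7 double bond. Hydrogenation of C6=C7 would add hydrogen syn to C7a–H and give the C7 epimer. Redox isomerization followed by base should instead give the trans-diequatorial arrangement of the target. The forward reaction needs a real thermodynamic preference for the equatorial formyl group.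

**Key disconnection (23 ⇐ 22 ⇒ 21).** The bonds C3a–C7a and C4–C5 are cut. Both carbocycles open to a chain, the tetrasubstituted alkene becomes an internal alkyne, and C7a is no longer a stereocentre. Against a cut at C4–C1' or a Diels–Alder with an alkene dienophile, this cut removes two rings and the hindered alkene at once. Precursor 21 has only three stereocentres (C1, C2, C1'). The forward reaction must close on one diene face only, which the cis CH2OTBS group on C7 should enforce.

**Chain union (21 ⇒ 20 ⇒ 12 + 18).** The C1–C2 bond is cut as an aldol. This sets C1 and C2 together and in the absolute sense, and it divides the chain into two halves of similar size. Imide 12 carries the alkyne and C1'. Dienal 18 carries the diene and the CH2O group of C7. The forward reaction is an auxiliary-controlled syn aldol with 1,2-addition to a β,β-disubstituted enal.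

**Alkyne half (12 ⇒ 9 ⇒ 7 ⇒ 6 ⇒ 5 ⇒ 1 + 2).** The C4–C1' bond is made first, as the addition of an acetylide to a carbonyl group, where hindrance is minimal. C1' then becomes stereogenic by enantioselective conjugate addition of the smallest group, methyl, to enynone 5. The ketone that enabled this addition is converted directly into the gem-dimethyl carbon (6 ⇒ 7). The forward reactions need 1,4- over 1,6-selectivity, good enantiocontrol, and a clean carbonyl-to-CMe2 exchange.

**Diene half (18 ⇒ 17 ⇒ 16 ⇒ 15 ⇒ 13).** The trisubstituted (Z)-alkene is cut at the C–vinyl bond. A syn-carbocupration of ynoate 15 fixes the geometry in one step from achiral, commercial material. The forward reaction must be quenched cold so that the geometry is kept.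

## Roads not taken

**Alternative 1 (the cut most chemists would draw first): the inter-ring bond C4–C1'.**
- Forward key step: union of the tricyclic enol triflate A1 (33 with OSO2CF3 on C4 in place of the cyclohexyl group) with a tertiary nucleophile. This is either the tertiary alkylzinc A3 under palladium or nickel catalysis, or the tertiary pinacol boronate A2 in a Zweifel olefination.
- Why the chosen plan is better: this bond forms a tetrasubstituted alkene next to a quaternary carbon. Reductive elimination would be slow, and β-hydride elimination of the tertiary alkyl metal would compete. A3 is configurationally labile, so C1' would be lost. The boron variant retains configuration, but it needs an anti-periplanar elimination that a six-membered ring cannot adopt, and an alkenyl metal that the lactone and the ester would not tolerate. The chosen plan makes the same bond as an sp–sp3 bond at the outset.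

**Alternative 2: C1–C2 and the lactone C–O bond together.**
- Forward key step: nucleophile-catalysed intramolecular aldol-lactonization of aldehyde acid A4, which closes the cyclopentane and the β-lactone at once.
- Why the chosen plan is better: A4 still contains the tetrasubstituted cyclohexene with its quaternary substituent and the trans C7/C7a pair, so the hardest part is only moved to a monocyclic precursor. Its formyl group sits on C7a, whose hydrogen is both α to the carbonyl and allylic, so amine bases would epimerize it or move C3a=C4 into conjugation. C1 and C2 would depend on a catalyst–substrate match. In the chosen plan C1 and C2 come from an auxiliary aldol and C7a is derived from them.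

**Alternative 3: C3a–C7a, C4–C5 and C6–C7 in a three-component cycloaddition.**
- Forward key step: metal-catalysed [2+2+2] cycloaddition of (E)-enyne A5 with ethene A6. It would give 28 directly, with C7 set stereospecifically by the alkene geometry.
- Why the chosen plan is better: the intermediate metallacyclopentene has a β-hydrogen and a β-oxygen (the CH2O group on C7) next to the metal. β-Elimination would compete with ethene insertion and with the slow sp3–sp2 reductive elimination. The (E)-alkene also lacks the cis substituent that gives the allylic strain, so C7a would be less well controlled. The dienyne version is fully intramolecular and its allyl-metal intermediate has no such escape. The price is two extra steps to set C7.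

Key step: step 12

## Route

Step 1
Reactants: 1 tert-butyl(dimethyl)(pent-4-yn-1-yloxy)silane; 2 3-ethoxycyclohex-2-en-1-one
Product: 5 3-[5-(TBS-oxy)pent-1-yn-1-yl]cyclohex-2-en-1-one, via lithium acetylide 3 (not isolated), via carbinol 4 (not isolated)
Conditions: n-BuLi, THF, −78 °C; 2, −78 → 0 °C; then 0.5 M aq. HCl, THF, 0 °C (brief)
Reagents that add atoms: water, O
Why: Stork–Danheiser sequence: the acetylide adds 1,2 to the vinylogous ester and mild acid hydrolyses the enol ether of 4 with loss of the tertiary hydroxyl, which transposes the carbonyl and gives the 3-alkynyl enone; no stereocentre is formed.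

Step 2
Reactants: 5 3-[5-(TBS-oxy)pent-1-yn-1-yl]cyclohex-2-en-1-one
Product: 6 (3R)-3-methyl-3-[5-(TBS-oxy)pent-1-yn-1-yl]cyclohexan-1-one
Conditions: MeMgBr, Cu(OTf)2 (3 mol %), leucinol-derived N-mesityl hydroxyalkyl imidazolinium hexafluorophosphate (chiral NHC precursor, 4 mol %), Et2O, −30 °C; then aq. NH4Cl
Reagents that add atoms: methylmagnesium bromide, C[Mg]Br
Why: Copper–NHC-catalysed asymmetric conjugate addition of a Grignard reagent to a cyclic enynone, a reaction type known to go 1,4 and not 1,6 and to build alkynyl-bearing quaternary centres; the ligand enantiomer is chosen so that methyl adds to the enone face that gives the (R) centre, the future C1'.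

Step 3
Reactants: 6 (3R)-3-methyl-3-[5-(TBS-oxy)pent-1-yn-1-yl]cyclohexan-1-one
Product: 7 tert-butyl(dimethyl)({5-[(1R)-1,3,3-trimethylcyclohexyl]pent-4-yn-1-yl}oxy)silane
Conditions: Me2Zn, TiCl4, CH2Cl2, −40 °C (gives Me2TiCl2); 6, −40 → 0 °C
Reagents that add atoms: dimethylzinc (both new methyl groups, delivered as Me2TiCl2), C[Zn]C
Why: Reetz geminal dimethylation: Me2TiCl2 adds methyl to the carbonyl, the tertiary titanium alkoxide ionises and a second methyl is transferred, so the ketone becomes the gem-dimethyl carbon; the quaternary centre is not involved, and loss of the silyl group here would be harmless because step 4 removes it anyway.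

Step 4
Reactants: 7 tert-butyl(dimethyl)({5-[(1R)-1,3,3-trimethylcyclohexyl]pent-4-yn-1-yl}oxy)silane
Product: 9 5-[(1R)-1,3,3-trimethylcyclohexyl]pent-4-ynoic acid, via free alcohol 8 (not isolated)
Conditions: CrO3, H2SO4, H2O, acetone, 0 °C
Reagents that add atoms: water, O
Why: Jones oxidation: the aqueous acid cleaves the primary silyl ether and chromic acid oxidises alcohol 8 through the aldehyde hydrate to the acid; the internal alkyne and the saturated ring are inert.

Step 5
Reactants: 9 5-[(1R)-1,3,3-trimethylcyclohexyl]pent-4-ynoic acid; 10 (4S)-4-benzyl-1,3-oxazolidin-2-one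
Product: 12 (4S)-4-benzyl-3-{5-[(1R)-1,3,3-trimethylcyclohexyl]pent-4-ynoyl}-1,3-oxazolidin-2-one, via mixed pivalic anhydride 11 (not isolated)
Conditions: t-BuCOCl, Et3N, THF, −20 °C; then 10, LiCl, −20 °C → rt
Reagents that add atoms: none
Why: Standard N-acylation of an Evans oxazolidinone through the mixed anhydride with LiCl activation; no stereocentre is touched.

Step 6
Reactants: 13 tert-butyl(dimethyl)(prop-2-yn-1-yloxy)silane
Product: 15 methyl 4-(TBS-oxy)but-2-ynoate, via lithium acetylide 14 (not isolated)
Conditions: n-BuLi, THF, −78 °C; ClCO2Me, −78 → 0 °C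
Reagents that add atoms: methyl chloroformate, COC(=O)Cl
Why: Acylation of a lithium acetylide with a chloroformate, a routine entry to 4-silyloxy-2-ynoates.

Step 7
Reactants: 15 methyl 4-(TBS-oxy)but-2-ynoate
Product: 16 methyl (2Z)-3-(TBS-oxymethyl)penta-2,4-dienoate
Conditions: CH2=CHMgBr, CuBr·SMe2, THF, −78 °C; 15, −78 °C; then aq. NH4Cl at −78 °C
Reagents that add atoms: vinylmagnesium bromide, C=C[Mg]Br
Why: syn-Carbocupration of an ynoate: vinyl adds to C3 and copper to C2 on the same face, and protonation at −78 °C, before the alkenylcopper can equilibrate through the allenoate, keeps the ester and CH2OTBS cis, which is the (2Z) geometry the diene needs.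

Step 8
Reactants: 16 methyl (2Z)-3-(TBS-oxymethyl)penta-2,4-dienoate
Product: 17 (2Z)-3-(TBS-oxymethyl)penta-2,4-dien-1-ol
Conditions: i-Bu2AlH, CH2Cl2, −78 °C; then aq. potassium sodium tartrate
Reagents that add atoms: none
Why: 1,2-Reduction of an α,β-unsaturated ester with a dialkylaluminium hydride; the diene and the silyl ether are untouched and the alkene geometry is retained.

Step 9
Reactants: 17 (2Z)-3-(TBS-oxymethyl)penta-2,4-dien-1-ol
Product: 18 (2Z)-3-(TBS-oxymethyl)penta-2,4-dienal
Conditions: MnO2, CH2Cl2, rt; used at once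
Reagents that add atoms: none
Why: MnO2 oxidises the allylic alcohol under neutral conditions, which should avoid Z/E isomerization of the enal.

Step 10
Reactants: 12 (4S)-4-benzyl-3-{5-[(1R)-1,3,3-trimethylcyclohexyl]pent-4-ynoyl}-1,3-oxazolidin-2-one; 18 (2Z)-3-(TBS-oxymethyl)penta-2,4-dienal
Product: 20 (4S)-4-benzyl-3-[(2S,3R,4Z)-3-hydroxy-5-(TBS-oxymethyl)-2-{3-[(1R)-1,3,3-trimethylcyclohexyl]prop-2-yn-1-yl}hepta-4,6-dienoyl]-1,3-oxazolidin-2-one, via boron enolate 19 (not isolated)
Conditions: Bu2BOTf, i-Pr2NEt, CH2Cl2, −78 → 0 °C; 18, −78 → 0 °C; then pH 7 phosphate buffer, MeOH, H2O2, 0 °C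
Reagents that add atoms: none
Why: Evans syn aldol: the (Z)-boron enolate reacts through a closed chair transition state on the face away from the benzyl group, which should give the 2,3-syn adduct with (2S,3R) configuration (the future C2 and C1); the β,β-disubstituted enal can only add 1,2.

Step 11
Reactants: 20 the aldol adduct
Product: 21 (4S)-4-benzyl-3-[(2S,3R,4Z)-3-(TBS-oxy)-5-(TBS-oxymethyl)-2-{3-[(1R)-1,3,3-trimethylcyclohexyl]prop-2-yn-1-yl}hepta-4,6-dienoyl]-1,3-oxazolidin-2-one
Conditions: TBSOTf, 2,6-lutidine, CH2Cl2, −78 °C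
Reagents that add atoms: tert-butyl(dimethyl)silyl triflate, CC(C)(C)[Si](C)(C)OS(=O)(=O)C(F)(F)F
Why: Buffered silylation of a secondary alcohol, which spares the acid-sensitive dienyl carbinol, blocks retro-aldol and elimination later, and adds bulk that reinforces the conformational control of step 12.

Step 12
Reactants: 21 the bis-silylated dienyne imide
Product: 22 (4S)-4-benzyl-3-{[(1R,2S,7aR)-1-(TBS-oxy)-7-(TBS-oxymethyl)-4-[(1R)-1,3,3-trimethylcyclohexyl]-2,3,5,7a-tetrahydro-1H-inden-2-yl]carbonyl}-1,3-oxazolidin-2-one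
Conditions: Ni(cod)2 (10 mol %), P(O-2-biphenylyl)3 (30 mol %), THF, 25 → 50 °C, argon, dilute
Reagents that add atoms: none
Why: Zerovalent nickel binds the alkyne and the adjacent diene double bond (C7=C7a in product numbering) and undergoes oxidative cyclization to forge C3a–C7a, giving an alkenyl(η3-allyl)nickel metallacycle that reductively eliminates the C4–C5 bond and releases the 1,4-cyclohexadiene. The closest known reaction type is the nickel–phosphite-catalysed intramolecular [4+2] cycloaddition of 1,3-dien-8-ynes with a three-atom tether, which accepts silyl-capped and therefore bulky alkynes near room temperature, whereas the thermal reaction of an unactivated dienyne would need temperatures that 21 cannot bear. The cyclopentane closes in the oxidative cyclization (C1, C2, C3 with C3a and C7a, exo with respect to the alkyne) and the six-membered ring closes in the reductive elimination from the seven-membered nickelacycle. The only new stereocentre, C7a, is controlled by C1: the CH2OTBS group on C7 is cis to C1 across the diene double bond, so allylic 1,3-strain holds the C1–H bond in the diene plane, puts C2 with its alkyne arm on one face and the OTBS group on the other, and the alkyne can reach C7a only from the face of C2, which places C7a–H cis to the C1 oxygen as in the target. The step needs face selectivity at the diene (secured by that cis substituent, which the connectivity of the target itself dictates), retention of the diene geometry (no hydride source is present) and cyclization in preference to dimerization (intramolecularity and dilution). The quaternary group sits on the alkyne carbon that bonds to the unsubstituted diene terminus C5, the least demanding partner, and as an sp substituent it points away from the metal while the first bond forms.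

Step 13
Reactants: 22 the bicyclic bis-silyl ether
Product: 23 (4S)-4-benzyl-3-{[(1R,2S,7aR)-1-(TBS-oxy)-7-(hydroxymethyl)-4-[(1R)-1,3,3-trimethylcyclohexyl]-2,3,5,7a-tetrahydro-1H-inden-2-yl]carbonyl}-1,3-oxazolidin-2-one
Conditions: HF·pyridine, pyridine, THF, 0 °C, argon
Reagents that add atoms: none
Why: A primary allylic silyl ether is cleaved much faster than a hindered secondary one under buffered HF·pyridine, a standard differentiation; the diene and the imide are inert.

Step 14
Reactants: 23 the allylic alcohol
Product: 26 (4S)-4-benzyl-3-{[(1R,2S,7R,7aS)-1-(TBS-oxy)-7-formyl-4-[(1R)-1,3,3-trimethylcyclohexyl]-2,3,5,6,7,7a-hexahydro-1H-inden-2-yl]carbonyl}-1,3-oxazolidin-2-one, via enol 24 (not isolated), via 7-epi aldehyde 25 (not isolated)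
Conditions: [Ir(cod)(PCy3)(py)]PF6 (5 mol %, activated with H2, then degassed), THF, rt; then DBU (0.2 equiv), rt
Reagents that add atoms: none
Why: Iridium-hydride-catalysed redox isomerization of a primary allylic alcohol: hydride addition and β-hydride elimination move the C6=C7 double bond to the enol, which tautomerises to the aldehyde as both C7 epimers; DBU then equilibrates the far more acidic aldehyde α-centre (not the imide α-centre) to the epimer with the formyl group equatorial and trans to C1, with C7–H anti to C7a–H.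

Step 15
Reactants: 26 the trans aldehyde
Product: 27 (4S)-4-benzyl-3-{[(1R,2S,7R,7aS)-1-(TBS-oxy)-7-(hydroxymethyl)-4-[(1R)-1,3,3-trimethylcyclohexyl]-2,3,5,6,7,7a-hexahydro-1H-inden-2-yl]carbonyl}-1,3-oxazolidin-2-one
Conditions: NaBH4, MeOH/THF, −40 °C
Reagents that add atoms: none
Why: Chemoselective borohydride reduction of an aldehyde at low temperature; the imide needs far more forcing conditions, and C7 is fixed once the carbonyl is gone.

Step 16
Reactants: 27 the primary alcohol
Product: 28 [(1R,2S,7R,7aS)-2-{[(4S)-4-benzyl-2-oxo-1,3-oxazolidin-3-yl]carbonyl}-1-(TBS-oxy)-4-[(1R)-1,3,3-trimethylcyclohexyl]-2,3,5,6,7,7a-hexahydro-1H-inden-7-yl]methyl butanoate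
Conditions: (n-PrCO)2O, Et3N, DMAP (cat.), CH2Cl2, 0 °C
Reagents that add atoms: butanoic anhydride, CCCC(=O)OC(=O)CCC
Why: DMAP-catalysed acylation of an unhindered primary alcohol.

Step 17
Reactants: 28 the silyl ether butyrate
Product: 29 [(1R,2S,7R,7aS)-2-{[(4S)-4-benzyl-2-oxo-1,3-oxazolidin-3-yl]carbonyl}-1-hydroxy-4-[(1R)-1,3,3-trimethylcyclohexyl]-2,3,5,6,7,7a-hexahydro-1H-inden-7-yl]methyl butanoate
Conditions: 48% aq. HF, MeCN, 0 °C → rt
Reagents that add atoms: none
Why: Acidic fluoride cleavage of the secondary silyl ether, which leaves the butyrate and the imide intact and avoids base-induced retro-aldol.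

Step 18
Reactants: 29 the β-hydroxy imide
Product: 31 (1R,2S,7R,7aS)-7-[(butanoyloxy)methyl]-1-hydroxy-4-[(1R)-1,3,3-trimethylcyclohexyl]-2,3,5,6,7,7a-hexahydro-1H-indene-2-carboxylic acid, via peroxy acid 30 (not isolated)
Conditions: LiOH, H2O2, THF/H2O, 0 °C; then aq. Na2SO3; then 1 M HCl to pH 3
Reagents that add atoms: hydrogen peroxide (as LiOOH), OO
Why: Hydroperoxide cleavage of an Evans imide: the α-effect nucleophile attacks the exocyclic imide carbonyl much faster than the unactivated butyrate or the ring carbamate, and sulfite reduces the peroxy acid to the acid; the free β-hydroxyl speeds the cleavage, and C2 should not epimerise at 0 °C.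

Step 19
Reactants: 31 the β-hydroxy acid
Product: 33 the target: the butanoate of the cis-fused β-lactone formed between the C2 carboxyl and the C1 oxygen of 31 with (1R,2S,7R,7aS) and (1'R) configuration, via mixed sulfonic anhydride 32 (not isolated)
Conditions: PhSO2Cl, pyridine, 0 → 4 °C
Reagents that add atoms: none
Why: β-Lactonization by carboxyl activation: the carboxylate forms the mixed carboxylic sulfonic anhydride and the cis C1 hydroxyl attacks the activated carbonyl (4-exo-trig), so the C1–O bond is never broken and C1 and C2 are retained; the primary hydroxyl is already acylated and cannot compete.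

## Compound list

1 | tert-butyl(dimethyl)(pent-4-yn-1-yloxy)silane | C#CCCCO[Si](C)(C)C(C)(C)C | starting material
2 | 3-ethoxycyclohex-2-en-1-one | CCOC1=CC(=O)CCC1 | starting material
3 | lithium acetylide of 1 | [Li]C#CCCCO[Si](C)(C)C(C)(C)C | intermediate (not isolated)
4 | lithium 3-ethoxy-1-[5-(TBS-oxy)pent-1-yn-1-yl]cyclohex-2-en-1-olate (racemic) | CCOC1=CC(O[Li])(C#CCCCO[Si](C)(C)C(C)(C)C)CCC1 | intermediate (not isolated)
5 | 3-[5-(TBS-oxy)pent-1-yn-1-yl]cyclohex-2-en-1-one | O=C1C=C(C#CCCCO[Si](C)(C)C(C)(C)C)CCC1 | intermediate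
6 | (3R)-3-methyl-3-[5-(TBS-oxy)pent-1-yn-1-yl]cyclohexan-1-one | CC(C)(C)[Si](C)(C)OCCCC#C[C@]1(C)CCCC(=O)C1 | intermediate
7 | tert-butyl(dimethyl)({5-[(1R)-1,3,3-trimethylcyclohexyl]pent-4-yn-1-yl}oxy)silane | CC(C)(C)[Si](C)(C)OCCCC#C[C@]1(C)CCCC(C)(C)C1 | intermediate
8 | 5-[(1R)-1,3,3-trimethylcyclohexyl]pent-4-yn-1-ol | OCCCC#C[C@]1(C)CCCC(C)(C)C1 | intermediate (not isolated)
9 | 5-[(1R)-1,3,3-trimethylcyclohexyl]pent-4-ynoic acid | OC(=O)CCC#C[C@]1(C)CCCC(C)(C)C1 | intermediate
10 | (4S)-4-benzyl-1,3-oxazolidin-2-one | O=C1N[C@@H](Cc2ccccc2)CO1 | starting material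
11 | mixed anhydride of 9 with pivalic acid | CC(C)(C)C(=O)OC(=O)CCC#C[C@]1(C)CCCC(C)(C)C1 | intermediate (not isolated)
12 | (4S)-4-benzyl-3-{5-[(1R)-1,3,3-trimethylcyclohexyl]pent-4-ynoyl}-1,3-oxazolidin-2-one | O=C(CCC#C[C@]1(C)CCCC(C)(C)C1)N1[C@@H](Cc2ccccc2)COC1=O | intermediate
13 | tert-butyl(dimethyl)(prop-2-yn-1-yloxy)silane | C#CCO[Si](C)(C)C(C)(C)C | starting material
14 | lithium acetylide of 13 | [Li]C#CCO[Si](C)(C)C(C)(C)C | intermediate (not isolated)
15 | methyl 4-(TBS-oxy)but-2-ynoate | COC(=O)C#CCO[Si](C)(C)C(C)(C)C | intermediate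
16 | methyl (2Z)-3-(TBS-oxymethyl)penta-2,4-dienoate | COC(=O)/C=C(/C=C)CO[Si](C)(C)C(C)(C)C | intermediate
17 | (2Z)-3-(TBS-oxymethyl)penta-2,4-dien-1-ol | OC/C=C(/C=C)CO[Si](C)(C)C(C)(C)C | intermediate
18 | (2Z)-3-(TBS-oxymethyl)penta-2,4-dienal | O=C/C=C(/C=C)CO[Si](C)(C)C(C)(C)C | intermediate
19 | (Z)-dibutylboron enolate of 12 | CCCCB(CCCC)O/C(=C\CC#C[C@]1(C)CCCC(C)(C)C1)N1[C@@H](Cc2ccccc2)COC1=O | intermediate (not isolated)
20 | (4S)-4-benzyl-3-[(2S,3R,4Z)-3-hydroxy-5-(TBS-oxymethyl)-2-{3-[(1R)-1,3,3-trimethylcyclohexyl]prop-2-yn-1-yl}hepta-4,6-dienoyl]-1,3-oxazolidin-2-one | O=C(N1[C@@H](Cc2ccccc2)COC1=O)[C@@H](CC#C[C@]1(C)CCCC(C)(C)C1)[C@H](O)/C=C(/C=C)CO[Si](C)(C)C(C)(C)C | intermediate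
21 | 3-O-TBS ether of 20 | O=C(N1[C@@H](Cc2ccccc2)COC1=O)[C@@H](CC#C[C@]1(C)CCCC(C)(C)C1)[C@H](O[Si](C)(C)C(C)(C)C)/C=C(/C=C)CO[Si](C)(C)C(C)(C)C | intermediate
22 | (4S)-4-benzyl-3-{[(1R,2S,7aR)-1-(TBS-oxy)-7-(TBS-oxymethyl)-4-[(1R)-1,3,3-trimethylcyclohexyl]-2,3,5,7a-tetrahydro-1H-inden-2-yl]carbonyl}-1,3-oxazolidin-2-one | CC(C)(C)[Si](C)(C)OCC1=CCC([C@]2(C)CCCC(C)(C)C2)=C2C[C@H](C(=O)N3[C@@H](Cc4ccccc4)COC3=O)[C@H](O[Si](C)(C)C(C)(C)C)[C@H]21 | intermediate
23 | 7-(hydroxymethyl) analogue of 22, (1R,2S,7aR) | OCC1=CCC([C@]2(C)CCCC(C)(C)C2)=C2C[C@H](C(=O)N3[C@@H](Cc4ccccc4)COC3=O)[C@H](O[Si](C)(C)C(C)(C)C)[C@H]21 | intermediate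
24 | enol of 26 (exocyclic C7=CH–OH, geometry open) | OC=C1CCC([C@]2(C)CCCC(C)(C)C2)=C2C[C@H](C(=O)N3[C@@H](Cc4ccccc4)COC3=O)[C@H](O[Si](C)(C)C(C)(C)C)[C@H]21 | intermediate (not isolated)
25 | (7S) epimer of 26 (formyl cis to C1) | O=C[C@H]1CCC([C@]2(C)CCCC(C)(C)C2)=C2C[C@H](C(=O)N3[C@@H](Cc4ccccc4)COC3=O)[C@H](O[Si](C)(C)C(C)(C)C)[C@H]21 | intermediate (not isolated)
26 | (4S)-4-benzyl-3-{[(1R,2S,7R,7aS)-1-(TBS-oxy)-7-formyl-4-[(1R)-1,3,3-trimethylcyclohexyl]-2,3,5,6,7,7a-hexahydro-1H-inden-2-yl]carbonyl}-1,3-oxazolidin-2-one | O=C[C@@H]1CCC([C@]2(C)CCCC(C)(C)C2)=C2C[C@H](C(=O)N3[C@@H](Cc4ccccc4)COC3=O)[C@H](O[Si](C)(C)C(C)(C)C)[C@H]21 | intermediate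
27 | 7-(hydroxymethyl) analogue of 26, (1R,2S,7R,7aS) | OC[C@@H]1CCC([C@]2(C)CCCC(C)(C)C2)=C2C[C@H](C(=O)N3[C@@H](Cc4ccccc4)COC3=O)[C@H](O[Si](C)(C)C(C)(C)C)[C@H]21 | intermediate
28 | butanoate of 27 | CCCC(=O)OC[C@@H]1CCC([C@]2(C)CCCC(C)(C)C2)=C2C[C@H](C(=O)N3[C@@H](Cc4ccccc4)COC3=O)[C@H](O[Si](C)(C)C(C)(C)C)[C@H]21 | intermediate
29 | 1-hydroxy analogue of 28 (silyl group removed) | CCCC(=O)OC[C@@H]1CCC([C@]2(C)CCCC(C)(C)C2)=C2C[C@H](C(=O)N3[C@@H](Cc4ccccc4)COC3=O)[C@H](O)[C@H]21 | intermediate
30 | peroxy acid corresponding to 31 | CCCC(=O)OC[C@@H]1CCC([C@]2(C)CCCC(C)(C)C2)=C2C[C@H](C(=O)OO)[C@H](O)[C@H]21 | intermediate (not isolated)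
31 | (1R,2S,7R,7aS)-7-[(butanoyloxy)methyl]-1-hydroxy-4-[(1R)-1,3,3-trimethylcyclohexyl]-2,3,5,6,7,7a-hexahydro-1H-indene-2-carboxylic acid | CCCC(=O)OC[C@@H]1CCC([C@]2(C)CCCC(C)(C)C2)=C2C[C@H](C(=O)O)[C@H](O)[C@H]21 | intermediate
32 | mixed anhydride of 31 with benzenesulfonic acid | CCCC(=O)OC[C@@H]1CCC([C@]2(C)CCCC(C)(C)C2)=C2C[C@H](C(=O)OS(=O)(=O)c3ccccc3)[C@H](O)[C@H]21 | intermediate (not isolated)
33 | butanoate of the cis-fused β-lactone (C2 carboxyl onto C1 oxygen) of 31; (1R,2S,7R,7aS), (1'R) | CCCC(=O)OC[C@@H]1CCC([C@]2(C)CCCC(C)(C)C2)=C2C[C@@H]3C(=O)O[C@@H]3[C@H]21 | target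

## Step count and risks

Total: 19 steps. Longest linear sequence: 15 steps (steps 1–5 and 10–19).

**Step 12 (key step).**
- What may go wrong: oxidative cyclization or reductive elimination may be slow at the alkyne carbon that bears the quaternary group. Diene oligomerization, loss of the diene geometry, or dehydrogenation of the 1,4-cyclohexadiene to an indane could then take over.
- Fallback, rings built one at a time, from 12 back to 26: An Evans aldol of 12 with acrolein should give (4S)-4-benzyl-3-[(2S,3R)-3-hydroxy-2-{3-[(1R)-1,3,3-trimethylcyclohexyl]prop-2-yn-1-yl}pent-4-enoyl]-1,3-oxazolidin-2-one F1. Silylation with TBSOTf and 2,6-lutidine gives its TBS ether F2. Ring-closing enyne metathesis (second-generation Grubbs catalyst RuCl2(H2IMes)(PCy3)(=CHPh), ethene atmosphere, toluene, 60 °C) gives the 1-vinylcyclopentene diene F3. A Diels–Alder reaction of F3 with acrolein (thermal or Me2AlCl-promoted) should add anti to the OTBS group with "ortho" orientation and give aldehyde 25, which DBU equilibrates to 26. This sequence is shorter, but both ring-forming steps are intermolecular or demand a ruthenium carbene next to the quaternary carbon, which is why it is held in reserve.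

**Step 14.**
- What may go wrong: the iridium hydride may walk the C6=C7 double bond through C5–H or C7a–H into conjugation with C3a=C4 instead of towards oxygen. The base equilibration may be incomplete, or silanol may be lost from the β-silyloxy imide.
- Fallback, from 23 back to 26: Oxidation of 23 with Dess–Martin periodinane (NaHCO3, CH2Cl2) gives the enal F4. Conjugate reduction of F4 with [(Ph3P)CuH]6 in toluene gives the saturated aldehyde as 25 and 26. Equilibration with DBU or piperidinium acetate then gives 26.

**Step 2.**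
- What may go wrong: enantioselectivity may erode with the small methyl Grignard reagent, or some 1,6-addition may give an allene.
- Fallback, reversed pairing at the quaternary centre, from 2 back to 8: Treatment of 2 with MeLi and then aqueous acid gives 3-methylcyclohex-2-en-1-one F5 (also commercial). Copper–NHC-catalysed asymmetric conjugate addition of the alane formed from trimethylsilylacetylene and i-Bu2AlH gives (3R)-3-methyl-3-[1-(trimethylsilyl)ethenyl]cyclohexan-1-one F6. Me2TiCl2 converts F6 into trimethyl{1-[(1R)-1,3,3-trimethylcyclohexyl]ethenyl}silane F7. N-Iodosuccinimide gives (1R)-1-(1-iodoethenyl)-1,3,3-trimethylcyclohexane F8. Elimination with t-BuOK gives (1R)-1-ethynyl-1,3,3-trimethylcyclohexane F9. Its lithium acetylide opens oxetane in the presence of BF3·OEt2 to give alcohol 8, which is oxidised as in step 4.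

**Step 3.**
- What may go wrong: the tertiary carbocation may eliminate to methylcyclohexenes or rearrange before the second methyl is transferred, or the Lewis acid may attack the alkyne.
- Fallback, gem-dimethyl group brought in with the ring, from 1 back to 7: Acetylide 3 (from 1) is added to commercial 3-ethoxy-5,5-dimethylcyclohex-2-en-1-one and the adduct is hydrolysed to 5,5-dimethyl-3-[5-(TBS-oxy)pent-1-yn-1-yl]cyclohex-2-en-1-one F10. The conjugate addition of step 2 gives (3S)-3,5,5-trimethyl-3-[5-(TBS-oxy)pent-1-yn-1-yl]cyclohexan-1-one F11. Condensation with tosylhydrazine gives the tosylhydrazone F12. Reduction of F12 with catecholborane followed by NaOAc removes the carbonyl under mild, non-cationic conditions and gives 7.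

## Further compounds

F1 | step 12 | (4S)-4-benzyl-3-[(2S,3R)-3-hydroxy-2-{3-[(1R)-1,3,3-trimethylcyclohexyl]prop-2-yn-1-yl}pent-4-enoyl]-1,3-oxazolidin-2-one | O=C(N1[C@@H](Cc2ccccc2)COC1=O)[C@@H](CC#C[C@]1(C)CCCC(C)(C)C1)[C@H](O)C=C
F2 | step 12 | 3-O-TBS ether of F1 | O=C(N1[C@@H](Cc2ccccc2)COC1=O)[C@@H](CC#C[C@]1(C)CCCC(C)(C)C1)[C@H](O[Si](C)(C)C(C)(C)C)C=C
F3 | step 12 | (4S)-4-benzyl-3-{[(1S,2R)-2-(TBS-oxy)-4-{1-[(1R)-1,3,3-trimethylcyclohexyl]ethenyl}cyclopent-3-en-1-yl]carbonyl}-1,3-oxazolidin-2-one | C=C([C@]1(C)CCCC(C)(C)C1)C1=C[C@@H](O[Si](C)(C)C(C)(C)C)[C@@H](C(=O)N2[C@@H](Cc3ccccc3)COC2=O)C1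
F4 | step 14 | (4S)-4-benzyl-3-{[(1R,2S,7aR)-1-(TBS-oxy)-7-formyl-4-[(1R)-1,3,3-trimethylcyclohexyl]-2,3,5,7a-tetrahydro-1H-inden-2-yl]carbonyl}-1,3-oxazolidin-2-one | O=CC1=CCC([C@]2(C)CCCC(C)(C)C2)=C2C[C@H](C(=O)N3[C@@H](Cc4ccccc4)COC3=O)[C@H](O[Si](C)(C)C(C)(C)C)[C@H]21
F5 | step 2 | 3-methylcyclohex-2-en-1-one | CC1=CC(=O)CCC1
F6 | step 2 | (3R)-3-methyl-3-[1-(trimethylsilyl)ethenyl]cyclohexan-1-one | C=C([Si](C)(C)C)[C@]1(C)CCCC(=O)C1
F7 | step 2 | trimethyl{1-[(1R)-1,3,3-trimethylcyclohexyl]ethenyl}silane | C=C([Si](C)(C)C)[C@]1(C)CCCC(C)(C)C1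
F8 | step 2 | (1R)-1-(1-iodoethenyl)-1,3,3-trimethylcyclohexane | C=C(I)[C@]1(C)CCCC(C)(C)C1
F9 | step 2 | (1R)-1-ethynyl-1,3,3-trimethylcyclohexane | C#C[C@]1(C)CCCC(C)(C)C1
F10 | step 3 | 5,5-dimethyl-3-[5-(TBS-oxy)pent-1-yn-1-yl]cyclohex-2-en-1-one | O=C1C=C(C#CCCCO[Si](C)(C)C(C)(C)C)CC(C)(C)C1
F11 | step 3 | (3S)-3,5,5-trimethyl-3-[5-(TBS-oxy)pent-1-yn-1-yl]cyclohexan-1-one | CC(C)(C)[Si](C)(C)OCCCC#C[C@]1(C)CC(=O)CC(C)(C)C1
F12 | step 3 | 4-methylbenzenesulfonylhydrazone of F11 | CC(C)(C)[Si](C)(C)OCCCC#C[C@]1(C)CC(=NNS(=O)(=O)c2ccc(C)cc2)CC(C)(C)C1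
A1 | alternative 1 | enol triflate: 33 with trifluoromethanesulfonyloxy on C4 in place of the trimethylcyclohexyl group | CCCC(=O)OC[C@@H]1CCC(OS(=O)(=O)C(F)(F)F)=C2C[C@@H]3C(=O)O[C@@H]3[C@H]21
A2 | alternative 1 | (S)-4,4,5,5-tetramethyl-2-(1,3,3-trimethylcyclohexyl)-1,3,2-dioxaborolane | CC1(C)OB(OC1(C)C)[C@]1(C)CCCC(C)(C)C1
A3 | alternative 1 | bromo(1,3,3-trimethylcyclohexyl)zinc (configurationally labile) | Br[Zn]C1(C)CCCC(C)(C)C1
A4 | alternative 2 | 3-{(5R,6S)-5-[(butanoyloxy)methyl]-6-formyl-2-[(1R)-1,3,3-trimethylcyclohexyl]cyclohex-1-en-1-yl}propanoic acid | CCCC(=O)OC[C@@H]1CCC([C@]2(C)CCCC(C)(C)C2)=C(CCC(=O)O)[C@H]1C=O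
A5 | alternative 3 | (4S)-4-benzyl-3-[(2S,3R,4E)-6-(butanoyloxy)-3-(TBS-oxy)-2-{3-[(1R)-1,3,3-trimethylcyclohexyl]prop-2-yn-1-yl}hex-4-enoyl]-1,3-oxazolidin-2-one | O=C(N1[C@@H](Cc2ccccc2)COC1=O)[C@@H](CC#C[C@]1(C)CCCC(C)(C)C1)[C@H](O[Si](C)(C)C(C)(C)C)/C=C/COC(=O)CCC
A6 | alternative 3 | ethene | C=C
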